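**Plan**

1. Retrosynthesis: the cis C2=C3 bond of the ten-membered carbocycle (C1–C10) is traced back to a CH2–SO2–CH2 unit, i.e. an eleven-membered cyclic sulfone. That ring is cut at its two C–S bonds (C3 allylic chloride, C2 tosylate) and then at C7–C8.
2. Enabling feature: C2 and C3 are the only adjacent unsubstituted ring carbons. C3 is allylic to C4=C5, so Ramberg–Bäcklund loss of SO2 makes the cis,cis C2–C5 diene and contracts the ring from eleven to ten atoms in one event.
3. Helpers: the 1,10-epoxide is stored as its diol acetonide (no epoxide next to a sulfonyl carbanion, no cyclodecatriene). The α-methylene lactone is stored as a silyl lactol and C8–O as a benzoate; all are restored afterwards.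
4. Forward order: fragment A (C8–C10, C1, C2) and fragment B (C3–C7, C11–C13, C15, butenolide ring) are joined at C7–C8 by indium allylation. Then follow the eleven-membered sulfide, the sulfone, the ten-membered ring, the C8 ester, the lactone and the epoxide.
5. Stereochemistry: C1/C10 come from one Sharpless epoxidation (C1 inverted by Payne opening, re-inverted on epoxide closure). C6 comes from a catalytic asymmetric alkynylation; C7 is relayed from C6; C8 is set by the chair allylation and then inverted by Mitsunobu. Both ring olefins are cis (directed hydroalumination; ring contraction).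

Key step: step 19

Remark: atom labels C1–C15 follow germacrane numbering (C6 = lactone O–CH, C8 = acyloxy carbon, C12 = lactone carbonyl, C15 = CH2OH); compound numbers are plain numerals.
Remark: the lactol carbon C12 of compounds 26–38 is assumed to be carried as an anomeric mixture and is left undefined in their SMILES, as are the transient centres of 9, 30, 32 and 33.

**Fragment A**

Step 1
Reactants: 1 pent-1-en-4-yne
Product: 3 (E)-3-methylhexa-2,5-dien-1-ol, via alkenyldimethylalane 2 (not isolated)
Conditions: Me3Al, Cp2ZrCl2 (cat.), CH2Cl2, 0 °C→rt; n-BuLi, then (CH2O)n, THF, −78 °C→rt; aq HCl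
Reagents that add atoms: trimethylaluminium, C[Al](C)C; formaldehyde (as paraformaldehyde), C=O
Why: Negishi zirconium-catalysed carboalumination adds methyl and aluminium syn across the terminal alkyne much faster than across the monosubstituted alkene, and the derived alanate is hydroxymethylated with retention, so the E allylic alcohol results.

Step 2
Reactants: 3 (E)-3-methylhexa-2,5-dien-1-ol
Product: 4 [(2R,3R)-3-methyl-3-(prop-2-en-1-yl)oxiran-2-yl]methanol
Conditions: Ti(OiPr)4 (10 mol %), D-(−)-diethyl tartrate, t-BuOOH, 4 Å MS, CH2Cl2, −20 °C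
Reagents that add atoms: tert-butyl hydroperoxide, CC(C)(C)OO
Why: Sharpless asymmetric epoxidation of the E allylic alcohol; D-(−)-diethyl tartrate delivers oxygen to the face that gives the (2R,3R)-epoxy alcohol (geraniol precedent), setting C1 and C10 in one event while the isolated vinyl group is untouched.

Step 3
Reactants: 4 [(2R,3R)-3-methyl-3-(prop-2-en-1-yl)oxiran-2-yl]methanol
Product: 6 (2S,3R)-3-methylhex-5-ene-1,2,3-triol, via Payne-isomer terminal epoxide 5 (not isolated)
Conditions: 0.5 M aq NaOH, t-BuOH, 75 °C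
Reagents that add atoms: water (as hydroxide), O
Why: Payne rearrangement (the alkoxide opens the epoxide at C1 with inversion) followed by hydroxide attack at the CH2 of the more reactive terminal epoxide gives the triol with C1 inverted and C10 unchanged, so the epoxide is stored as a diol from which a second inversion at C1 will regenerate it.

Step 4
Reactants: 6 (2S,3R)-3-methylhex-5-ene-1,2,3-triol
Product: 7 (2S,3R)-2,3-dihydroxy-3-methylhex-5-en-1-yl 4-methylbenzenesulfonate
Conditions: TsCl, Et3N, Bu2SnO (cat.), CH2Cl2, 0 °C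
Reagents that add atoms: 4-methylbenzenesulfonyl chloride, Cc1ccc(cc1)S(Cl)(=O)=O
Why: Dibutyltin oxide-catalysed sulfonylation of the terminal 1,2-diol is selective for the primary hydroxyl.

Step 5
Reactants: 7 (2S,3R)-2,3-dihydroxy-3-methylhex-5-en-1-yl 4-methylbenzenesulfonate
Product: 8 [(4S,5R)-2,2,5-trimethyl-5-(prop-2-en-1-yl)-1,3-dioxolan-4-yl]methyl 4-methylbenzenesulfonate
Conditions: Me2C(OMe)2, PPTS (cat.), CH2Cl2, rt
Reagents that add atoms: 2,2-dimethoxypropane, COC(C)(C)OC
Why: Acid-catalysed transketalisation closes the dioxolane on the secondary/tertiary diol, which makes the C1 oxygen a poor leaving group and removes all acidic OH before the later carbanion chemistry.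

Step 6
Reactants: 8 [(4S,5R)-2,2,5-trimethyl-5-(prop-2-en-1-yl)-1,3-dioxolan-4-yl]methyl 4-methylbenzenesulfonate
Product: 10 [(4S,5R)-2,2,5-trimethyl-5-(2-oxoethyl)-1,3-dioxolan-4-yl]methyl 4-methylbenzenesulfonate (fragment A), via ozonide 9 (not isolated)
Conditions: O3, CH2Cl2, −78 °C; PPh3
Reagents that add atoms: ozone, [O-][O+]=O
Why: Ozonolysis of the terminal alkene with reductive work-up gives the β-alkoxy aldehyde under neutral conditions (no β-elimination); tosylate and ketal are inert.

**Fragment B**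

Step 7
Reactants: 11 (E)-but-2-enal; 12 tert-butyldiphenyl(prop-2-yn-1-yloxy)silane
Product: 13 (S,E)-1-[(tert-butyldiphenylsilyl)oxy]hept-5-en-2-yn-4-ol
Conditions: Me2Zn, (R,R)-ProPhenol (10 mol %), Ph3P=O (20 mol %), toluene, 0 °C
Reagents that add atoms: none
Why: Zinc–ProPhenol catalysed asymmetric 1,2-addition of the alkynylzinc to the enal sets C6; the ligand antipode that gives the (S)-carbinol shown is to be used, and both antipodes are commercial.

Step 8
Reactants: 13 (S,E)-1-[(tert-butyldiphenylsilyl)oxy]hept-5-en-2-yn-4-ol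
Product: 15 (S,2Z,5E)-1-[(tert-butyldiphenylsilyl)oxy]-2-iodohepta-2,5-dien-4-ol, via cyclic alkenylalanate 14 (not isolated)
Conditions: NaAlH2(OCH2CH2OMe)2, THF, 0 °C; I2, −78 °C
Reagents that add atoms: iodine, II
Why: Hydroxyl-directed trans-hydroalumination of the propargylic alcohol places aluminium on the distal alkyne carbon cis to the carbinol carbon (five-membered alanate), and iodinolysis with retention gives the vinyl iodide that fixes the C4=C5 geometry.

Step 9
Reactants: 15 (S,2Z,5E)-1-[(tert-butyldiphenylsilyl)oxy]-2-iodohepta-2,5-dien-4-ol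
Product: 16 (S,2E,5E)-2-{[(tert-butyldiphenylsilyl)oxy]methyl}hepta-2,5-diene-1,4-diol (CH2OH cis to the carbinol carbon)
Conditions: Bu3SnCH2OH, Pd(PPh3)4 (5 mol %), dioxane, 90 °C
Reagents that add atoms: (tributylstannyl)methanol, OC[Sn](CCCC)(CCCC)CCCC
Why: Migita–Kosugi–Stille coupling transfers the α-oxygenated CH2OH group with retention of olefin geometry, so C3 enters cis to C6 and C15 stays trans.

Step 10
Reactants: 16 (S,2E,5E)-2-{[(tert-butyldiphenylsilyl)oxy]methyl}hepta-2,5-diene-1,4-diol
Product: 18 (S,2Z,5E)-2-(chloromethyl)-1-[(tert-butyldiphenylsilyl)oxy]hepta-2,5-dien-4-ol, via primary allylic mesylate 17 (not isolated)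
Conditions: MsCl, 2,4,6-collidine, LiCl, DMF, 0 °C
Reagents that add atoms: lithium chloride, [Li+].[Cl-]
Why: Under Collington–Meyers conditions the primary allylic hydroxyl is mesylated selectively and displaced by chloride (SN2) faster than the neutral cis hydroxyl can close a dihydrofuran.

Step 11
Reactants: 18 (S,2Z,5E)-2-(chloromethyl)-1-[(tert-butyldiphenylsilyl)oxy]hepta-2,5-dien-4-ol
Product: 19 2-(bromomethyl)acrylate ester of 18
Conditions: 2-(bromomethyl)acrylic acid, DCC, DMAP (5 mol %), CH2Cl2, −10 °C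
Reagents that add atoms: 2-(bromomethyl)acrylic acid, C=C(CBr)C(=O)O
Why: Steglich esterification of the secondary alcohol under nearly neutral conditions leaves C6 and both allylic halides untouched.

Step 12
Reactants: 19 2-(bromomethyl)acrylate ester of 18
Product: 20 (5R)-3-(bromomethyl)-5-[(Z)-2-(chloromethyl)-3-(tert-butyldiphenylsilyloxy)prop-1-en-1-yl]furan-2(5H)-one (fragment B)
Conditions: second-generation Grubbs catalyst (5 mol %), CH2Cl2, 40 °C
Reagents that add atoms: none
Why: Ring-closing metathesis between the propenyl group and the acrylate forms the five-membered butenolide with loss of propene; the trisubstituted chloroalkene is too hindered to take part.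

**Side-chain acid**

Step 13
Reactants: 21 4-methylfuran-2(5H)-one
Product: 23 (Z)-4-acetoxy-3-methylbut-2-enoic acid, via sodium hydroxy-enoate 22 (not isolated)
Conditions: aq NaOH, rt; Ac2O, pyridine, 0 °C; aq HCl
Reagents that add atoms: sodium hydroxide, [Na+].[OH-]; acetic anhydride, CC(=O)OC(C)=O
Why: Saponification opens the butenolide to the hydroxy carboxylate whose CH2OH and carboxylate are cis (Z) by construction, and O-acetylation blocks relactonisation.

**Union, ring contraction and endgame**

Step 14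
Reactants: 10 fragment A aldehyde; 20 fragment B bromomethyl butenolide
Product: 24 C8-epi hydroxy lactone (6,7-trans α-methylene-γ-lactone; C8 carbinol epimeric to the target)
Conditions: In powder, THF/sat. aq NH4Cl, rt
Reagents that add atoms: none
Why: In this indium Barbier allylation the allylindium reacts at its γ-carbon (C7) anti to the C6 substituent, giving the 6,7-trans α-methylene lactone, while the closed chair transition state with the aldehyde chain equatorial sets C8 opposite to the target; indium does not insert into the allylic chloride or the tosylate.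

Step 15
Reactants: 24 C8-epi hydroxy lactone
Product: 25 C8 benzoate (C8 inverted to the target configuration)
Conditions: PhCO2H, PPh3, DIAD, THF, 0 °C→rt
Reagents that add atoms: benzoic acid, OC(=O)c1ccccc1
Why: Mitsunobu esterification inverts C8 by SN2 displacement of the oxyphosphonium by benzoate, which gives the C8 configuration of the target and a hindered ester as protecting group.

Step 16
Reactants: 25 C8 benzoate
Product: 27 silyl lactol benzoate (C12 O-TBS acetal), via aluminium lactolate 26 (not isolated)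
Conditions: i-Bu2AlH (1.2 equiv), CH2Cl2, −78 °C; pyridine, TBSOTf, −78→0 °C
Reagents that add atoms: tert-butyldimethylsilyl trifluoromethanesulfonate, CC(C)(C)[Si](C)(C)OS(=O)(=O)C(F)(F)F
Why: Diisobutylaluminium hydride at −78 °C reduces the lactone by 1,2-addition to a stable aluminium hemiacetal in preference to the hindered secondary benzoate, and in situ silylation (reductive silylation, the silyl counterpart of Rychnovsky reductive acetylation) masks the Michael acceptor as a base-stable silyl lactol without freeing a lactol.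

Step 17
Reactants: 27 silyl lactol benzoate
Product: 29 eleven-membered cyclic sulfide, via sodium allylic thiolate 28 (not isolated)
Conditions: Na2S·9H2O, EtOH/THF, 55 °C, slow addition, 2 mM
Reagents that add atoms: sodium sulfide, [Na+].[Na+].[S-2]
Why: In this double SN2 thioetherification sulfide displaces the reactive allylic chloride first and the resulting thiolate closes the eleven-membered ring on the primary tosylate (11-exo-tet) under high dilution, the cis C4=C5 olefin and the two fused five-membered rings pre-folding the chain.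

Step 18
Reactants: 29 eleven-membered cyclic sulfide
Product: 31 eleven-membered cyclic sulfone, via sulfoxide 30 (not isolated)
Conditions: (NH4)6Mo7O24·4H2O (10 mol %), 30% H2O2, EtOH, 0 °C→rt
Reagents that add atoms: hydrogen peroxide, OO
Why: Molybdate-catalysed peroxide oxidation converts sulfide to sulfone chemoselectively; the electron-poor alkenes, the ester and the acetals are not attacked.

Step 19
Reactants: 31 eleven-membered cyclic sulfone
Product: 34 ten-membered cis,cis-diene benzoate, via α-bromo sulfone 32 (not isolated), via episulfone 33 (not isolated)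
Conditions: CBr2F2, KOH/Al2O3, t-BuOH/CH2Cl2, 0 °C→rt
Reagents that add atoms: none
Why: Ramberg–Bäcklund reaction in the Meyers–Chan form: KOH on alumina deprotonates the allylic α-CH2 (C3), CBr2F2 brominates the carbanion, the α′-carbanion at C2 displaces bromide to give the thiirane 1,1-dioxide, and cheletropic loss of SO2 forms C2=C3, so the eleven-membered ring loses sulfur and becomes the ten-membered carbocycle. The closest known reaction type is the Ramberg–Bäcklund ring contraction of medium-ring sulfones to cycloalkenes and of allylic sulfones to conjugated dienes. The only ring closed is the transient episulfone (3-exo-tet); the carbocycle arises by contraction, not by a new macrocyclisation. No stereocentre is created; the olefin should be cis because the 1,3-elimination favours the cis-fused episulfone, extrusion is stereospecific, and a cis,cis-1,3-diene is far less strained in a ten-membered ring than the cis,trans isomer, so kinetic and thermodynamic control agree. The step needs episulfone formation to outrun β-elimination of the C1 oxygen and vinylogous elimination towards C6–O; the ketal oxygen is a poor leaving group (β-alkoxy sulfones are known substrates) and bromination at C3 followed by 3-exo displacement is fast at 0 °C. Base-sensitive functions are absent because the epoxide is stored as the diol acetonide, the α-methylene lactone as the silyl lactol and C8–O as a hindered benzoate; a C1=C10 olefin at this stage would instead give a cyclodeca-1,3,5-triene prone to 6π-electrocyclisation.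

Step 20
Reactants: 34 ten-membered cis,cis-diene benzoate
Product: 35 ten-membered diene C8 alcohol
Conditions: i-Bu2AlH (2.5 equiv), CH2Cl2, −78 °C; aq KNaC4H4O6
Reagents that add atoms: none
Why: Reductive cleavage of the benzoate, the only ester present, by diisobutylaluminium hydride frees the C8 hydroxyl without base.

Step 21
Reactants: 35 ten-membered diene C8 alcohol; 23 (Z)-4-acetoxy-3-methylbut-2-enoic acid
Product: 37 C8 ester silyl lactol, via mixed anhydride 36 (not isolated)
Conditions: 23, 2,4,6-Cl3C6H2COCl, Et3N, THF; then 35, DMAP, toluene, rt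
Reagents that add atoms: none
Why: Yamaguchi esterification through the mixed anhydride acylates the hindered C8 hydroxyl, the only free hydroxyl, without isomerising the Z enoate.

Step 22
Reactants: 37 C8 ester silyl lactol
Product: 38 C8 ester lactol
Conditions: HF·pyridine, pyridine, THF, 0 °C
Reagents that add atoms: none
Why: Buffered fluoride cleaves the labile anomeric silyl ether selectively over the primary TBDPS ether; since O8 is acylated, the free lactol can only close on O6.

Step 23
Reactants: 38 C8 ester lactol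
Product: 39 α-methylene lactone acetonide
Conditions: TEMPO (20 mol %), PhI(OAc)2, CH2Cl2, rt
Reagents that add atoms: none
Why: Oxoammonium oxidation (TEMPO/PhI(OAc)2) converts the lactol into the α-methylene γ-lactone; no other free hydroxyl is present.

Step 24
Reactants: 39 α-methylene lactone acetonide
Product: 40 C1,C10-diol
Conditions: AcOH/H2O/THF (3:1:1), 40 °C
Reagents that add atoms: none
Why: Mild aqueous acid hydrolyses the isopropylidene ketal through its ketal carbon; esters, lactone, diene and the TBDPS ether are stable under these conditions.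

Step 25
Reactants: 40 C1,C10-diol
Product: 42 15-O-TBDPS ether of the target, via C1 mesylate 41 (not isolated)
Conditions: Ms2O, Et3N, CH2Cl2, −30 °C; DBU, −30→0 °C
Reagents that add atoms: none
Why: The secondary C1 hydroxyl is mesylated selectively (the tertiary C10 hydroxyl is inert) and displaced intramolecularly by the C10 alkoxide (3-exo-tet, inversion at C1), which restores the configuration installed in step 2 and gives the trans-disposed 1,10-epoxide.

Step 26
Reactants: 42 15-O-TBDPS ether of the target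
Product: 43 target compound CNP0292814.1
Conditions: Bu4NF, AcOH, THF, 0 °C→rt
Reagents that add atoms: none
Why: Acetic acid-buffered fluoride cleaves the primary TBDPS ether without opening the vinyl epoxide, adding to the α-methylene lactone or cleaving the esters.

**Compound list**

1 | pent-1-en-4-yne | C=CCC#C | starting material
2 | (E)-dimethyl(2-methylpenta-1,4-dien-1-yl)alane | C=CC/C(C)=C/[Al](C)C | intermediate
3 | (E)-3-methylhexa-2,5-dien-1-ol | OC/C=C(\C)CC=C | intermediate
4 | [(2R,3R)-3-methyl-3-(prop-2-en-1-yl)oxiran-2-yl]methanol | OC[C@H]1O[C@]1(C)CC=C | intermediate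
5 | (2R)-2-[(2S)-oxiran-2-yl]pent-4-en-2-ol (Payne isomer) | C=CC[C@@](C)(O)[C@@H]1CO1 | intermediate
6 | (2S,3R)-3-methylhex-5-ene-1,2,3-triol | OC[C@H](O)[C@](C)(O)CC=C | intermediate
7 | (2S,3R)-2,3-dihydroxy-3-methylhex-5-en-1-yl 4-methylbenzenesulfonate | Cc1ccc(cc1)S(=O)(=O)OC[C@H](O)[C@](C)(O)CC=C | intermediate
8 | [(4S,5R)-2,2,5-trimethyl-5-(prop-2-en-1-yl)-1,3-dioxolan-4-yl]methyl 4-methylbenzenesulfonate | Cc1ccc(cc1)S(=O)(=O)OC[C@@H]1OC(C)(C)O[C@]1(C)CC=C | intermediate
9 | 1,2,4-trioxolane (ozonide) of 8 | Cc1ccc(cc1)S(=O)(=O)OC[C@@H]1OC(C)(C)O[C@]1(C)CC2OCOO2 | intermediate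
10 | [(4S,5R)-2,2,5-trimethyl-5-(2-oxoethyl)-1,3-dioxolan-4-yl]methyl 4-methylbenzenesulfonate (fragment A) | Cc1ccc(cc1)S(=O)(=O)OC[C@@H]1OC(C)(C)O[C@]1(C)CC=O | intermediate
11 | (E)-but-2-enal | C/C=C/C=O | starting material
12 | tert-butyldiphenyl(prop-2-yn-1-yloxy)silane | C#CCO[Si](c1ccccc1)(c1ccccc1)C(C)(C)C | starting material
13 | (S,E)-1-[(tert-butyldiphenylsilyl)oxy]hept-5-en-2-yn-4-ol | C/C=C/[C@H](O)C#CCO[Si](c1ccccc1)(c1ccccc1)C(C)(C)C | intermediate
14 | sodium cyclic alkoxy(alkenyl)alanate from 13 (aluminium on C4, cis to C6) | [Na+].C/C=C/[C@@H]1O[Al-](OCCOC)(OCCOC)C(CO[Si](c2ccccc2)(c2ccccc2)C(C)(C)C)=C1 | intermediate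
15 | (S,2Z,5E)-1-[(tert-butyldiphenylsilyl)oxy]-2-iodohepta-2,5-dien-4-ol | C/C=C/[C@H](O)/C=C(I)/CO[Si](c1ccccc1)(c1ccccc1)C(C)(C)C | intermediate
16 | (S,2E,5E)-2-{[(tert-butyldiphenylsilyl)oxy]methyl}hepta-2,5-diene-1,4-diol (CH2OH cis to C4) | C/C=C/[C@H](O)/C=C(CO)/CO[Si](c1ccccc1)(c1ccccc1)C(C)(C)C | intermediate
17 | primary allylic methanesulfonate of 16 | C/C=C/[C@H](O)/C=C(COS(C)(=O)=O)/CO[Si](c1ccccc1)(c1ccccc1)C(C)(C)C | intermediate
18 | (S,2Z,5E)-2-(chloromethyl)-1-[(tert-butyldiphenylsilyl)oxy]hepta-2,5-dien-4-ol | C/C=C/[C@H](O)/C=C(CCl)/CO[Si](c1ccccc1)(c1ccccc1)C(C)(C)C | intermediate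
19 | 2-(bromomethyl)acrylate ester of 18 | C=C(CBr)C(=O)O[C@@H](/C=C/C)/C=C(CCl)/CO[Si](c1ccccc1)(c1ccccc1)C(C)(C)C | intermediate
20 | (5R)-3-(bromomethyl)-5-[(Z)-2-(chloromethyl)-3-(tert-butyldiphenylsilyloxy)prop-1-en-1-yl]furan-2(5H)-one (fragment B) | O=C1O[C@H](/C=C(CCl)/CO[Si](c2ccccc2)(c2ccccc2)C(C)(C)C)C=C1CBr | intermediate
21 | 4-methylfuran-2(5H)-one | CC1=CC(=O)OC1 | starting material
22 | sodium (Z)-4-hydroxy-3-methylbut-2-enoate | [Na+].[O-]C(=O)/C=C(/C)CO | intermediate
23 | (Z)-4-acetoxy-3-methylbut-2-enoic acid | OC(=O)/C=C(/C)COC(C)=O | intermediate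
24 | C8-epi hydroxy lactone: 6,7-trans α-methylene-γ-lactone with free C8-OH (epimeric to the target), C3 chloride, C15 OTBDPS, C1/C10 acetonide, C2 tosylate | C=C1C(=O)O[C@H](/C=C(CCl)/CO[Si](c2ccccc2)(c2ccccc2)C(C)(C)C)[C@H]1[C@@H](O)C[C@@]3(C)OC(C)(C)O[C@H]3COS(=O)(=O)c4ccc(C)cc4 | intermediate
25 | C8 benzoate of the C8-inverted alcohol (target configuration at C6, C7, C8) | C=C1C(=O)O[C@H](/C=C(CCl)/CO[Si](c2ccccc2)(c2ccccc2)C(C)(C)C)[C@H]1[C@H](OC(=O)c5ccccc5)C[C@@]3(C)OC(C)(C)O[C@H]3COS(=O)(=O)c4ccc(C)cc4 | intermediate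
26 | diisobutylaluminium lactolate of 25 | C=C1C(O[Al](CC(C)C)CC(C)C)O[C@H](/C=C(CCl)/CO[Si](c2ccccc2)(c2ccccc2)C(C)(C)C)[C@H]1[C@H](OC(=O)c5ccccc5)C[C@@]3(C)OC(C)(C)O[C@H]3COS(=O)(=O)c4ccc(C)cc4 | intermediate
27 | silyl lactol benzoate (C12 O-TBS acetal of the reduced lactone) | C=C1C(O[Si](C)(C)C(C)(C)C)O[C@H](/C=C(CCl)/CO[Si](c2ccccc2)(c2ccccc2)C(C)(C)C)[C@H]1[C@H](OC(=O)c5ccccc5)C[C@@]3(C)OC(C)(C)O[C@H]3COS(=O)(=O)c4ccc(C)cc4 | intermediate
28 | sodium C3 allylic thiolate of 27 | [Na+].C=C1C(O[Si](C)(C)C(C)(C)C)O[C@H](/C=C(C[S-])/CO[Si](c2ccccc2)(c2ccccc2)C(C)(C)C)[C@H]1[C@H](OC(=O)c5ccccc5)C[C@@]3(C)OC(C)(C)O[C@H]3COS(=O)(=O)c4ccc(C)cc4 | intermediate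
29 | eleven-membered cyclic sulfide (S between C2 and C3) | C=C1C(O[Si](C)(C)C(C)(C)C)O[C@@H]2/C=C(CO[Si](c3ccccc3)(c3ccccc3)C(C)(C)C)\CSC[C@@H]4OC(C)(C)O[C@]4(C)C[C@@H](OC(=O)c5ccccc5)[C@@H]12 | intermediate
30 | cyclic sulfoxide | C=C1C(O[Si](C)(C)C(C)(C)C)O[C@@H]2/C=C(CO[Si](c3ccccc3)(c3ccccc3)C(C)(C)C)\CS(=O)C[C@@H]4OC(C)(C)O[C@]4(C)C[C@@H](OC(=O)c5ccccc5)[C@@H]12 | intermediate
31 | eleven-membered cyclic sulfone | C=C1C(O[Si](C)(C)C(C)(C)C)O[C@@H]2/C=C(CO[Si](c3ccccc3)(c3ccccc3)C(C)(C)C)\CS(=O)(=O)C[C@@H]4OC(C)(C)O[C@]4(C)C[C@@H](OC(=O)c5ccccc5)[C@@H]12 | intermediate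
32 | α-bromo sulfone (Br at C3) | C=C1C(O[Si](C)(C)C(C)(C)C)O[C@@H]2/C=C(CO[Si](c3ccccc3)(c3ccccc3)C(C)(C)C)\C(Br)S(=O)(=O)C[C@@H]4OC(C)(C)O[C@]4(C)C[C@@H](OC(=O)c5ccccc5)[C@@H]12 | intermediate
33 | cis-fused episulfone (thiirane 1,1-dioxide on C2–C3) | C=C1C(O[Si](C)(C)C(C)(C)C)O[C@@H]2/C=C(CO[Si](c3ccccc3)(c3ccccc3)C(C)(C)C)\C6C(S6(=O)=O)[C@@H]4OC(C)(C)O[C@]4(C)C[C@@H](OC(=O)c5ccccc5)[C@@H]12 | intermediate
34 | ten-membered cis,cis-diene benzoate | C=C1C(O[Si](C)(C)C(C)(C)C)O[C@@H]2/C=C(CO[Si](c3ccccc3)(c3ccccc3)C(C)(C)C)\C=C/[C@@H]4OC(C)(C)O[C@]4(C)C[C@@H](OC(=O)c5ccccc5)[C@@H]12 | intermediate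
35 | ten-membered diene C8 alcohol | C=C1C(O[Si](C)(C)C(C)(C)C)O[C@@H]2/C=C(CO[Si](c3ccccc3)(c3ccccc3)C(C)(C)C)\C=C/[C@@H]4OC(C)(C)O[C@]4(C)C[C@@H](O)[C@@H]12 | intermediate
36 | mixed anhydride of 23 with 2,4,6-trichlorobenzoic acid | CC(=O)OC/C(C)=C\C(=O)OC(=O)c1c(Cl)cc(Cl)cc1Cl | intermediate
37 | C8 (Z)-4-acetoxy-3-methylbut-2-enoate, silyl lactol | C=C1C(O[Si](C)(C)C(C)(C)C)O[C@@H]2/C=C(CO[Si](c3ccccc3)(c3ccccc3)C(C)(C)C)\C=C/[C@@H]4OC(C)(C)O[C@]4(C)C[C@@H](OC(=O)/C=C(/C)COC(C)=O)[C@@H]12 | intermediate
38 | C8 ester, free lactol | C=C1C(O)O[C@@H]2/C=C(CO[Si](c3ccccc3)(c3ccccc3)C(C)(C)C)\C=C/[C@@H]4OC(C)(C)O[C@]4(C)C[C@@H](OC(=O)/C=C(/C)COC(C)=O)[C@@H]12 | intermediate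
39 | α-methylene lactone with C1/C10 acetonide and C15 OTBDPS | C=C1C(=O)O[C@@H]2/C=C(CO[Si](c3ccccc3)(c3ccccc3)C(C)(C)C)\C=C/[C@@H]4OC(C)(C)O[C@]4(C)C[C@@H](OC(=O)/C=C(/C)COC(C)=O)[C@@H]12 | intermediate
40 | C1,C10-diol (C1 epimeric to the epoxide carbon) | C=C1C(=O)O[C@@H]2/C=C(CO[Si](c3ccccc3)(c3ccccc3)C(C)(C)C)\C=C/[C@H](O)[C@](C)(O)C[C@@H](OC(=O)/C=C(/C)COC(C)=O)[C@@H]12 | intermediate
41 | C1 methanesulfonate of 40 | C=C1C(=O)O[C@@H]2/C=C(CO[Si](c3ccccc3)(c3ccccc3)C(C)(C)C)\C=C/[C@H](OS(C)(=O)=O)[C@](C)(O)C[C@@H](OC(=O)/C=C(/C)COC(C)=O)[C@@H]12 | intermediate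
42 | 15-O-TBDPS ether of the target | C=C1C(=O)O[C@@H]2/C=C(CO[Si](c3ccccc3)(c3ccccc3)C(C)(C)C)\C=C/[C@H]4O[C@]4(C)C[C@@H](OC(=O)/C=C(/C)COC(C)=O)[C@@H]12 | intermediate
43 | CNP0292814.1 | C=C1C(=O)O[C@@H]2/C=C(CO)\C=C/[C@H]3O[C@]3(C)C[C@@H](OC(=O)/C=C(/C)COC(C)=O)[C@@H]12 | target

**Step count**

Total: 26 steps. Longest linear sequence: 19 steps (steps 1–6, then 14–26; the branch through steps 7–12 is equally long).

**Steps most likely to fail**

Step 19 (ring contraction). The sulfonyl carbanions may eliminate instead of closing the episulfone: β-loss of the C1 oxygen, vinylogous loss of the C6 oxygen, or over-bromination; partial formation of the trans olefin is also possible. The fallback sets out from sulfide 29 and separates halogenation from the basic step. N-Chlorosuccinimide in CH2Cl2 at 0 °C chlorinates the sulfide at the allylic C3 to give the α-chloro sulfide F2. Oxidation with mCPBA/NaHCO3 at −20 °C gives the α-chloro sulfone F3. Brief treatment with t-BuOK in THF at −78 °C then effects the 1,3-elimination and SO2 loss from a defined halosulfone and returns to the route at 34.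

Step 17 (macrocyclisation). The intermolecular first displacement may be followed by oligomerisation, or sulfide may attack both ends. The fallback sets out from 27: potassium thioacetate in DMF at 0 °C displaces only the allylic chloride and gives the allylic thioacetate F1. Methanolysis with K2CO3 in MeOH/THF at 2 mM then releases the thiolate at low stationary concentration, so that the only electrophile it meets is its own tosylate; the route is rejoined at 29.

Step 25 (epoxide closure). The dienylic C1 mesylate may ionise and give allylic transposition or attack of O10 at C3 instead of C1. The fallback sets out from diol 40 and uses cyclodehydration with PPh3/DIAD in THF at 0 °C. The secondary hydroxyl is activated as an oxyphosphonium and displaced at once by the neighbouring tertiary hydroxyl with inversion, without a free sulfonate or added base. It returns to the route at 42 and makes no new compound (F0).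

**Further compounds**

F1 | step 17 | C3 allylic thioacetate of 27 (tosylate retained) | C=C1C(O[Si](C)(C)C(C)(C)C)O[C@H](/C=C(CSC(C)=O)/CO[Si](c2ccccc2)(c2ccccc2)C(C)(C)C)[C@H]1[C@H](OC(=O)c5ccccc5)C[C@@]3(C)OC(C)(C)O[C@H]3COS(=O)(=O)c4ccc(C)cc4
F2 | step 19 | α-chloro sulfide (Cl at C3) of 29 | C=C1C(O[Si](C)(C)C(C)(C)C)O[C@@H]2/C=C(CO[Si](c3ccccc3)(c3ccccc3)C(C)(C)C)\C(Cl)SC[C@@H]4OC(C)(C)O[C@]4(C)C[C@@H](OC(=O)c5ccccc5)[C@@H]12
F3 | step 19 | α-chloro sulfone (Cl at C3) | C=C1C(O[Si](C)(C)C(C)(C)C)O[C@@H]2/C=C(CO[Si](c3ccccc3)(c3ccccc3)C(C)(C)C)\C(Cl)S(=O)(=O)C[C@@H]4OC(C)(C)O[C@]4(C)C[C@@H](OC(=O)c5ccccc5)[C@@H]12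
F0 | step 25 | none | none
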